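## Structural features

Daphnodorin C joins a 4,6-dihydroxybenzofuran-3(2H)-one (O1, spiro C2, C3=O, C3a–C7a) and a 2-aryl-2,3-dihydrobenzofuran (O1′, C2′ bearing 4-hydroxyphenyl, C3′ = the same spiro carbon) at one spiro atom; the benzo ring of the dihydrofuran is ring A of a (2S)-4′,5-dihydroxyflavan, bonded through flavan O7 (= O1′) and flavan C8. The spiro carbon is fully substituted (O1, C3 carbonyl, flavan C8, C2′) and stands directly next to the benzylic O–CH–aryl centre C2′; both are S, and the aryl group on C2′ is cis to O1 and trans to the C3 carbonyl across the dihydrofuran ring. The third stereocentre, flavan C2 (S), lies four bonds from the spiro carbon on the far side of a flat arene and cannot steer the other two, so their absolute configuration needs its own source. Fragile points are the two benzylic aryl-ether bonds (C2′–O7 and flavan C2–O1), which ionise through p-quinone methides once the 4-hydroxyphenyl groups are free, the α-aryloxy ketone at the spiro carbon, and the oxidisable phloroglucinol-type rings. Regiochemistry on flavan ring A (C8 against C6, O7 against O5) is a second, hidden problem. The real difficulty is the contiguous spiro/benzylic pair: flavan C8 is joined to the α-carbon and O7 to the benzylic β-carbon of an aurone unit, whereas conjugate addition of the nucleophilic C8 would join it to the β-carbon, and the quaternary centre must be made with the right face relative to C2′. The feature the key step exploits is that the spiro carbon carries exactly the O1/aryl pair of C2 of a 2-arylbenzofuran while its neighbour C3 is a ketone bonded to C3a: the spiro ketone is therefore the 1,2-shift isomer of the C2–C3 epoxide of a benzofuran whose C3 holds C2′, that is, of a six-membered 2H-chromene ring (O7, C2′, benzofuran C3, benzofuran C2, flavan C8, flavan C7) that contracts to the dihydrofuran. In one sentence, the route makes the spiro centre by epoxidation-triggered semipinacol ring contraction of a 6-aryl-6H-benzofuro[3,2-c]chromene (a 6-arylpterocarpene) built on the flavan.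

## Logic of the disconnections

21 to 20: the five O–benzyl bonds are cut. All phenols are masked as one ether type because free p-hydroxybenzyl ethers epimerise and free phloroglucinol rings would not survive the oxidant of the key step. The demand is a neutral hydrogenolysis that spares the benzylic C–O ring bonds.

20 to 18 (through 19): the bond spiro C2–C2′ is cut and C2′ is reattached to the carbonyl carbon C3 (retro-semipinacol); the epoxide oxygen is then removed. In pterocarpan locants C2′ is C6, C3 is C6a, the spiro carbon is C11a, O1 is O11 and flavan C8 is C11b. The gain is large: the quaternary spiro stereocentre disappears, two contiguous stereocentres reduce to the single centre C6, and the spiro bis-heterocycle becomes a flat fused tetracycle. The forward step must epoxidise anti to the C6 aryl group, ionise at C11a and not at C6a, and shift C6 in a concerted, suprafacial way.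

18 to 16 + 17: the C6–aryl bond is cut. C6 is the only new stereocentre, and in 16 it is an acetal carbon that ionises to a flat, stabilised benzopyrylium ion, so a chiral catalyst can set it. The aryl group then comes from a commercial boronic acid. The forward step needs catalyst-controlled face selectivity (the flavan centre is too far away) and non-acidic conditions so that the product does not ionise again.

16 to 15: the acetal bonds C6–O5 and C6–OEt are cut and the MOM group is put back on flavan O7. The ring closes by itself once O7 is freed next to the formyl group. The acid must leave the benzyl ethers and the flavan ring intact.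

15 to 13 + 9 (through 14): the biaryl bond flavan C8–benzofuran C2 is cut, the most convergent cut, into two fragments of similar size. C2–H of 13 is its most acidic site (next to the ring oxygen, ortho to the formyl group), and C8–Br of 9 comes from a regioselective bromination. The demand is a hindered Negishi coupling that tolerates an aldehyde.

13 to 12 to 11 to 10: the C3–CHO bond, the O–Tf bond and two O–benzyl bonds are cut. The ketone of 10 marks C3 unambiguously; electrophilic formylation of a 4,6-dialkoxybenzofuran would go elsewhere (C2 or C7).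

9 to 8: the C8–Br bond is cut. C8 is the least hindered doubly activated position of the 5,7-dialkoxyflavan ring; the forward step must stop at monobromination.

8 to 7 to 6: the flavan O1–C2 bond is cut (ether formation with inversion) and then the carbinol C–H bond (asymmetric transfer hydrogenation). Flavan C2 is thus set by a catalyst on a simple aryl alkyl ketone. The demand is a clean SN2 closure at a p-alkoxybenzylic carbon.

6 to 5 to 3 + 4: the alkene is restored and the enone C=C bond is cut (aldol condensation), which gives two simple aromatic pieces.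

3 to 2 to 1: one O–benzyl and one O–MOM bond are cut. The three phenols of 1 are told apart by acidity and chelation: the para-OH takes MOM (it becomes flavan O7, the oxygen released selectively in step 12), one ortho-OH takes benzyl (flavan O5), and the remaining chelated OH becomes flavan O1.

## Other disconnections considered

Alternative 1: the first idea, a formal [3+2] of the flavan phenol with an aurone unit. The cut is flavan C8–spiro C2 plus O7–C2′. The forward key step would be acid-promoted opening of the aurone-type spiro-epoxide A1 by the flavan phenol A2 at the benzylic carbon, followed by Friedel–Crafts closure of C8 onto the C2 hemiketal. Both bonds would form at flat cations (a p-alkoxybenzyl cation at C2′, a 3-oxo-oxocarbenium ion at C2). Neither the configuration at C2′ nor that at the spiro carbon is relayed by a stereospecific event, and nothing controls them relative to flavan C2. C-alkylation of the phloroglucinol ring of A2 at C2′ (at C6 or C8) would compete with O-alkylation and lead to the constitutional isomer. The chosen plan forms the same two bonds at defined positions before any stereocentre exists and then relays one catalyst-set centre through a 1,2-shift.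

Alternative 2: cut the spiro C2–O1 bond. The forward key step would be oxidative C–O spirocyclisation of the 3-aroyl-2-aryl-2,3-dihydrobenzofuran A3 (enolisation, then hypervalent iodine or α-halogenation and displacement by the ortho-phenol). The stereocentre α to the ketone of A3 is erased on enolisation. The new C–O bond would form on the face away from the neighbouring aryl group, which places O1 trans to that aryl, the opposite of the target. The same oxidising conditions can dehydrogenate A3 to the aromatic 2-aryl-3-aroylbenzofuran. A3 itself carries two stereocentres that need their own synthesis, so the plan is also longer.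

Alternative 3: cut the spiro C2–C3 bond and the O1–aryl bond. The forward key step would be 1,2-addition of a 2-fluoro-4,6-bis(benzyloxy)benzoyl anion equivalent to the flavan-fused 2-aryl-benzofuran-3(2H)-one A4, followed by SNAr closure by the tertiary alkoxide. A4 is the keto tautomer of an aromatic 3-hydroxybenzofuran: its C2′–H is removed by any basic nucleophile, which erases the configuration at C2′ and turns the ketone into an unreactive enolate. Addition to such a hindered, enolisable ketone is poor, and the route needs more steps than the chosen one.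

Key step: step 14

Remark on the chemistry: 1, 4, 10 and 17 are taken as commercial, DMDO and TMPZnCl·LiCl are made beforehand by the standard procedures, the tetracyclic intermediates carry pterocarpan locants as given above, and in step 13 the ligand antipode is chosen that gives the 6S epimer (the two C6 epimers are diastereomers and can be told apart by HPLC or NMR).

## Route

Step 1
Reactants: 1 2,4,6-trihydroxybenzaldehyde
Product: 2 2,6-dihydroxy-4-(methoxymethoxy)benzaldehyde
Conditions: MOMCl (1.0 equiv), i-Pr2NEt, THF, 0 °C
Reagents that add atoms: chloromethyl methyl ether, COCCl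
Why: The 4-OH is the most acidic phenol and the only one not hydrogen-bonded to the formyl group, so one equivalent of electrophile should alkylate it selectively (Williamson-type O-alkylation).

Step 2
Reactants: 2 2,6-dihydroxy-4-(methoxymethoxy)benzaldehyde
Product: 3 2-(benzyloxy)-6-hydroxy-4-(methoxymethoxy)benzaldehyde
Conditions: BnBr (1.05 equiv), K2CO3, acetone, rt
Reagents that add atoms: benzyl bromide, BrCc1ccccc1
Why: Williamson benzylation of one of two equivalent ortho-phenols; the remaining phenol is then strongly chelated to the aldehyde and should resist a second alkylation.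

Step 3
Reactants: 3 2-(benzyloxy)-6-hydroxy-4-(methoxymethoxy)benzaldehyde; 4 1-[4-(benzyloxy)phenyl]ethan-1-one
Product: 5 (E)-3-[2-(benzyloxy)-6-hydroxy-4-(methoxymethoxy)phenyl]-1-[4-(benzyloxy)phenyl]prop-2-en-1-one
Conditions: KOH (50% aq.), EtOH, rt
Reagents that add atoms: none
Why: Claisen–Schmidt condensation of a salicylaldehyde with an acetophenone; dehydration gives the conjugated E-enone, and MOM and benzyl ethers are stable to hydroxide.

Step 4
Reactants: 5 (E)-3-[2-(benzyloxy)-6-hydroxy-4-(methoxymethoxy)phenyl]-1-[4-(benzyloxy)phenyl]prop-2-en-1-one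
Product: 6 3-[2-(benzyloxy)-6-hydroxy-4-(methoxymethoxy)phenyl]-1-[4-(benzyloxy)phenyl]propan-1-one
Conditions: H2 (1 atm), 10% Pd/C, Ph2S (0.01 equiv), EtOAc, rt
Reagents that add atoms: none
Why: Sulfide-poisoned Pd/C hydrogenates the enone C=C bond while leaving benzyl ethers and the aryl ketone untouched (chemoselective catalytic hydrogenation).

Step 5
Reactants: 6 3-[2-(benzyloxy)-6-hydroxy-4-(methoxymethoxy)phenyl]-1-[4-(benzyloxy)phenyl]propan-1-one
Product: 7 (1R)-1-[4-(benzyloxy)phenyl]-3-[2-(benzyloxy)-6-hydroxy-4-(methoxymethoxy)phenyl]propan-1-ol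
Conditions: RuCl[(R,R)-TsDPEN](p-cymene) (1 mol%), HCO2H/Et3N (5:2), DMF, rt
Reagents that add atoms: none
Why: Noyori–Ikariya asymmetric transfer hydrogenation of an aryl alkyl ketone; the (R,R)-catalyst delivers hydride to the face that gives the R carbinol (same sense as acetophenone to (R)-1-phenylethanol), and the free phenol and the MOM ether are tolerated.

Step 6
Reactants: 7 (1R)-1-[4-(benzyloxy)phenyl]-3-[2-(benzyloxy)-6-hydroxy-4-(methoxymethoxy)phenyl]propan-1-ol
Product: 8 (2S)-5-(benzyloxy)-2-[4-(benzyloxy)phenyl]-7-(methoxymethoxy)chromane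
Conditions: PPh3, DIAD, THF, 0 °C
Reagents that add atoms: none
Why: Intramolecular Mitsunobu etherification (6-exo-tet); the phenoxide displaces the activated carbinol oxygen with inversion, so the R carbinol should give the 2S flavan.

Step 7
Reactants: 8 (2S)-5-(benzyloxy)-2-[4-(benzyloxy)phenyl]-7-(methoxymethoxy)chromane
Product: 9 (2S)-5-(benzyloxy)-2-[4-(benzyloxy)phenyl]-8-bromo-7-(methoxymethoxy)chromane
Conditions: NBS (1.0 equiv), CH2Cl2, −78 to 0 °C
Reagents that add atoms: N-bromosuccinimide, O=C1CCC(=O)N1Br
Why: Electrophilic aromatic bromination of a 5,7-dialkoxyflavan; C8 (between the ring oxygen and O7) is less hindered than C6 (between two exocyclic ethers) and is the usual site of monobromination in this ring type.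

Step 8
Reactants: 10 4,6-dihydroxybenzofuran-3(2H)-one
Product: 11 4,6-bis(benzyloxy)benzofuran-3(2H)-one
Conditions: BnBr (2.2 equiv), K2CO3, DMF, rt
Reagents that add atoms: benzyl bromide, BrCc1ccccc1
Why: Williamson O-benzylation of both phenols; with a weak base the phenoxides react faster than the C2 methylene.

Step 9
Reactants: 11 4,6-bis(benzyloxy)benzofuran-3(2H)-one
Product: 12 4,6-bis(benzyloxy)benzofuran-3-yl trifluoromethanesulfonate
Conditions: Tf2O, i-Pr2NEt, CH2Cl2, −78 to 0 °C
Reagents that add atoms: trifluoromethanesulfonic anhydride, O=S(=O)(OS(=O)(=O)C(F)(F)F)C(F)(F)F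
Why: O-triflation of the enol form of the coumaranone, driven by aromatisation to the benzofuran; it fixes the future carbon substituent at C3.

Step 10
Reactants: 12 4,6-bis(benzyloxy)benzofuran-3-yl trifluoromethanesulfonate
Product: 13 4,6-bis(benzyloxy)benzofuran-3-carbaldehyde
Conditions: Pd(OAc)2 (5 mol%), dppp (5 mol%), CO (1 atm), Et3SiH, Et3N, DMF, 70 °C
Reagents that add atoms: carbon monoxide, [C-]#[O+]
Why: Palladium-catalysed reductive carbonylation (formylation) of an enol/aryl triflate: oxidative addition, CO insertion and hydride transfer from the silane to the acyl-palladium species.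

Step 11
Reactants: 13 4,6-bis(benzyloxy)benzofuran-3-carbaldehyde; 9 (2S)-5-(benzyloxy)-2-[4-(benzyloxy)phenyl]-8-bromo-7-(methoxymethoxy)chromane
Product: 15 4,6-bis(benzyloxy)-2-[(2S)-5-(benzyloxy)-2-[4-(benzyloxy)phenyl]-7-(methoxymethoxy)chroman-8-yl]benzofuran-3-carbaldehyde, via [4,6-bis(benzyloxy)-3-formylbenzofuran-2-yl]zinc chloride 14 (not isolated)
Conditions: TMPZnCl·LiCl (1.2 equiv), THF, 25 °C; then 9, Pd(OAc)2 (4 mol%), SPhos (8 mol%), THF, 60 °C
Reagents that add atoms: TMPZnCl·LiCl, CC1(C)CCCC(C)(C)N1[Zn]Cl.[Li+].[Cl-]
Why: Directed zincation with a Knochel–Hauser base at the most acidic C–H (C2, next to the ring oxygen and ortho to the formyl group) puts ZnCl on the intermediate 14, and Negishi coupling then replaces it by the flavan C8, so no atom of the base remains in 15. The arylzinc does not add to the aldehyde, and a biarylphosphine ligand handles the di-ortho-substituted bromide.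

Step 12
Reactants: 15 4,6-bis(benzyloxy)-2-[(2S)-5-(benzyloxy)-2-[4-(benzyloxy)phenyl]-7-(methoxymethoxy)chroman-8-yl]benzofuran-3-carbaldehyde
Product: 16 7,9-bis(benzyloxy)-6-ethoxy-6H-benzofuro[3,2-c]chromene whose chromene benzo ring is ring A of the (2S)-5-(benzyloxy)-2-[4-(benzyloxy)phenyl]chromane (O5 = flavan O7; C11b = flavan C8; mixture of C6 epimers)
Conditions: HCl (1.25 M in EtOH), THF, 40 °C
Reagents that add atoms: ethanol, CCO
Why: Acid-catalysed acetal exchange removes the MOM group, and the freed phenol closes onto the neighbouring aldehyde (6-exo-trig) to a lactol that is trapped as its ethyl acetal through the stabilised benzopyrylium ion; the C6 configuration is irrelevant because it is erased in step 13.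

Step 13
Reactants: 16 7,9-bis(benzyloxy)-6-ethoxy-6H-benzofuro[3,2-c]chromene on the (2S)-flavan (C6 epimers); 17 [4-(benzyloxy)phenyl]boronic acid
Product: 18 (6S)-7,9-bis(benzyloxy)-6-[4-(benzyloxy)phenyl]-6H-benzofuro[3,2-c]chromene whose chromene benzo ring is ring A of the (2S)-5-(benzyloxy)-2-[4-(benzyloxy)phenyl]chromane (O5 = flavan O7; C11b = flavan C8)
Conditions: Ni(cod)2 (10 mol%), TADDOL-derived chiral phosphonite (12 mol%), 17 (2 equiv), dioxane/t-AmOH, 40 °C
Reagents that add atoms: none
Why: Nickel-catalysed enantioselective arylation of a 2-alkoxy-2H-chromene acetal with an arylboronic acid: boron-assisted ionisation to the flat benzopyrylium ion, oxidative addition of chiral Ni(0) at C6 (C11a is fully substituted and part of the furan), transmetalation and reductive elimination. C6 is set by the ligand (catalyst control).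

Step 14
Reactants: 18 (6S)-6-aryl-6H-benzofuro[3,2-c]chromene (6-arylpterocarpene) on the (2S)-flavan
Product: 20 penta-O-benzyl-daphnodorin C, via pterocarpene 6a,11a-epoxide 19 (not isolated)
Conditions: DMDO (1.1 equiv, acetone), CH2Cl2, −78 °C; then warm to −20 °C (BF3·OEt2, 5 mol%, only if 19 persists)
Reagents that add atoms: dimethyldioxirane, CC1(C)OO1
Why: Proposed new method: DMDO epoxidises the electron-rich, tetrasubstituted C6a=C11a enol-ether bond of the benzofuran to 19, whose C11a–O bond then ionises because C11a is at once an oxocarbenium carbon (O11) and benzylic to the coplanar trioxygenated flavan ring, and the C6a alkoxide drives a suprafacial 1,2-shift of C6 from C6a to C11a, anti to the departing oxygen, which turns C6a into the ketone; the closest known reaction types are the oxidative rearrangement of 2,3-disubstituted indoles to spiro-pseudoindoxyls and the semipinacol rearrangement of 2,3-epoxy ethers, not yet shown for a pterocarpene with an α-aryloxybenzyl migrating group. The dihydrofuran ring is not closed by a cyclisation but arises by contraction of the six-membered chromene ring (6 to 5) through the 1,2-shift, and the coumaranone ring is already present because its O11–C11a bond is never broken. C2′ (the migrating C6) should keep its S configuration, since a concerted shift proceeds with retention at the migrating carbon and the new bond takes the place and the priority rank of the old one. The spiro centre is fixed by the face of epoxidation, because C6 must arrive on the face opposite to the epoxide oxygen; this places the aryl group on C2′ cis to O1 and trans to the new carbonyl (spiro C2 S), as in the target, so the one stereocentre of 18 controls both. Face selectivity is needed and should come from the C6 aryl group, which is pushed pseudo-axial by the peri 7-benzyloxy group and shields one face of the double bond. Regioselective opening at C11a and not at C6a is needed and should come from the extra lone-pair stabilisation by O11. Only C6 can migrate, since the other substituent on C6a is the ring carbon C6b tied to O11. A low temperature and a non-polar medium are chosen to keep the shift concerted.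

Step 15
Reactants: 20 penta-O-benzyl-daphnodorin C
Product: 21 daphnodorin C
Conditions: H2 (1 atm), 20% Pd(OH)2/C, EtOAc/MeOH, rt
Reagents that add atoms: none
Why: Catalytic hydrogenolysis of the five aryl benzyl ethers under neutral conditions; aryl O-benzyl bonds cleave faster than the cyclic benzylic ether bonds, and no stereocentre is touched.

## Compound list

1 | 2,4,6-trihydroxybenzaldehyde | O=Cc1c(O)cc(O)cc1O | starting material
2 | 2,6-dihydroxy-4-(methoxymethoxy)benzaldehyde | O=Cc1c(O)cc(OCOC)cc1O | intermediate
3 | 2-(benzyloxy)-6-hydroxy-4-(methoxymethoxy)benzaldehyde | O=Cc1c(O)cc(OCOC)cc1OCc1ccccc1 | intermediate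
4 | 1-[4-(benzyloxy)phenyl]ethan-1-one | CC(=O)c1ccc(OCc2ccccc2)cc1 | starting material
5 | (E)-3-[2-(benzyloxy)-6-hydroxy-4-(methoxymethoxy)phenyl]-1-[4-(benzyloxy)phenyl]prop-2-en-1-one | O=C(/C=C/c1c(O)cc(OCOC)cc1OCc1ccccc1)c1ccc(OCc2ccccc2)cc1 | intermediate
6 | 3-[2-(benzyloxy)-6-hydroxy-4-(methoxymethoxy)phenyl]-1-[4-(benzyloxy)phenyl]propan-1-one | O=C(CCc1c(O)cc(OCOC)cc1OCc1ccccc1)c1ccc(OCc2ccccc2)cc1 | intermediate
7 | (1R)-1-[4-(benzyloxy)phenyl]-3-[2-(benzyloxy)-6-hydroxy-4-(methoxymethoxy)phenyl]propan-1-ol | O[C@H](CCc1c(O)cc(OCOC)cc1OCc1ccccc1)c1ccc(OCc2ccccc2)cc1 | intermediate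
8 | (2S)-5-(benzyloxy)-2-[4-(benzyloxy)phenyl]-7-(methoxymethoxy)chromane | COCOc1cc(OCc2ccccc2)c2c(c1)O[C@H](c1ccc(OCc3ccccc3)cc1)CC2 | intermediate
9 | (2S)-5-(benzyloxy)-2-[4-(benzyloxy)phenyl]-8-bromo-7-(methoxymethoxy)chromane | COCOc1cc(OCc2ccccc2)c2c(c1Br)O[C@H](c1ccc(OCc3ccccc3)cc1)CC2 | intermediate
10 | 4,6-dihydroxybenzofuran-3(2H)-one | O=C1COc2cc(O)cc(O)c12 | starting material
11 | 4,6-bis(benzyloxy)benzofuran-3(2H)-one | O=C1COc2cc(OCc3ccccc3)cc(OCc3ccccc3)c12 | intermediate
12 | 4,6-bis(benzyloxy)benzofuran-3-yl trifluoromethanesulfonate | O=S(=O)(Oc1coc2cc(OCc3ccccc3)cc(OCc3ccccc3)c12)C(F)(F)F | intermediate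
13 | 4,6-bis(benzyloxy)benzofuran-3-carbaldehyde | O=Cc1coc2cc(OCc3ccccc3)cc(OCc3ccccc3)c12 | intermediate
14 | [4,6-bis(benzyloxy)-3-formylbenzofuran-2-yl]zinc chloride (LiCl complex in solution) | O=Cc1c([Zn]Cl)oc2cc(OCc3ccccc3)cc(OCc3ccccc3)c12 | intermediate (not isolated)
15 | 4,6-bis(benzyloxy)-2-[(2S)-5-(benzyloxy)-2-[4-(benzyloxy)phenyl]-7-(methoxymethoxy)chroman-8-yl]benzofuran-3-carbaldehyde | COCOc1cc(OCc2ccccc2)c3c(c1-c1oc4cc(OCc5ccccc5)cc(OCc5ccccc5)c4c1C=O)O[C@H](c1ccc(OCc4ccccc4)cc1)CC3 | intermediate
16 | 7,9-bis(benzyloxy)-6-ethoxy-6H-benzofuro[3,2-c]chromene fused through O5/C11b to the (2S)-5-(benzyloxy)-2-[4-(benzyloxy)phenyl]chromane (cyclic ethyl acetal, C6 epimers) | CCOC1Oc2cc(OCc6ccccc6)c3c(c2-c2oc4cc(OCc5ccccc5)cc(OCc5ccccc5)c4c21)O[C@H](c1ccc(OCc2ccccc2)cc1)CC3 | intermediate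
17 | [4-(benzyloxy)phenyl]boronic acid | OB(O)c1ccc(OCc2ccccc2)cc1 | starting material
18 | (6S)-7,9-bis(benzyloxy)-6-[4-(benzyloxy)phenyl]-6H-benzofuro[3,2-c]chromene fused through O5/C11b to the (2S)-5-(benzyloxy)-2-[4-(benzyloxy)phenyl]chromane (6-arylpterocarpene) | O1c2cc(OCc6ccccc6)c3c(c2-c2oc4cc(OCc5ccccc5)cc(OCc5ccccc5)c4c2[C@@H]1c1ccc(OCc2ccccc2)cc1)O[C@H](c1ccc(OCc2ccccc2)cc1)CC3 | intermediate
19 | 6a,11a-epoxide of 18 (epoxide oxygen anti to the C6 aryl group) | O1c2cc(OCc6ccccc6)c3c(c2[C@]24Oc5cc(OCc7ccccc7)cc(OCc7ccccc7)c5[C@]2(O4)[C@@H]1c1ccc(OCc2ccccc2)cc1)O[C@H](c1ccc(OCc2ccccc2)cc1)CC3 | intermediate (not isolated)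
20 | penta-O-benzyl-daphnodorin C (spiro C2 S, C2′ S, flavan C2 S) | O=C1c2c(OCc3ccccc3)cc(OCc3ccccc3)cc2O[C@]12c1c(cc(OCc3ccccc3)c3c1O[C@H](c1ccc(OCc4ccccc4)cc1)CC3)O[C@H]2c1ccc(OCc3ccccc3)cc1 | intermediate
21 | daphnodorin C | O=C1c2c(O)cc(O)cc2O[C@]12c1c(cc(O)c3c1O[C@H](c1ccc(O)cc1)CC3)O[C@H]2c1ccc(O)cc1 | target

## Step count and least certain steps

Total: 15 steps. Longest linear sequence: 12 steps (steps 1–7 and 11–15); the benzofuran branch (steps 8–10) joins at step 11.

Step 14 (key step, proposed new method). The most likely failure is opening of the epoxide at the wrong carbon: C6a is benzylic to the trioxygenated benzofuran ring, and ionisation there leads to quinone-methide valence isomerisation or to migration of flavan C8, which gives the isomeric 3-spiro-benzofuran-2-one. A second risk is a stepwise shift, by heterolysis of the C6a–C6 bond to a benzofuran-3-olate and an aryl-stabilised oxocarbenium ion followed by recombination, which would erode the transfer of configuration from C6. The fallback sets out from 18 and uses known reactions. Catalytic OsO4 with NMO (acetone/water, 0 °C) should dihydroxylate the enol-ether double bond of the benzofuran on the face anti to the C6 aryl group to give the cis-6a,11a-diol F1, a cyclic hemiketal. A pinacol rearrangement started by selective ionisation of the hemiketal hydroxyl (PPTS in CH2Cl2, or TMSOTf/2,6-lutidine at −78 °C) then moves C6 to C11a and returns to the route at 20. This separates the oxidation from the ionisation and makes the ionising site a hemiketal, the more easily ionised of the two hydroxyls.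

Step 13. Poor facial discrimination or slow oxidative addition may result, because the acetal carbon is flanked by the peri benzyloxy group and the benzopyrylium ion is strongly stabilised. The fallback sets out from 12 and 9 and replaces catalyst-controlled arylation by asymmetric ketone reduction and a stereoretentive ring closure. Carbonylative Suzuki coupling of 12 with 17 (PdCl2(dppf), CO, K2CO3, anisole, 80 °C) gives the ketone F2. Zincation with TMPZnCl·LiCl and Negishi coupling with 9 give the biaryl ketone F3. Aqueous HCl in THF removes the MOM group to give the hydroxy ketone F4 (in equilibrium with its cyclic hemiketal), and PhNTf2/Et3N gives the aryl triflate F5. Me-CBS (the antipode that gives S at the new centre) with BH3·SMe2 should reduce F5 to the (S)-carbinol F6, with the twisted, doubly ortho-flanked benzofuranyl group acting as the large substituent. Intramolecular palladium-catalysed C–O coupling (Pd(OAc)2, t-BuXPhos, Cs2CO3, toluene, 80 °C) closes the chromene with retention, since the carbinol C–O bond is not broken, and returns to the route at 18.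

Step 11. The coupling of two hindered partners may be slower than protodezincation of 14. The fallback reverses the polarity and sets out from 14 and 9. Quenching 14 with iodine gives the 2-iodo aldehyde F7. Bromine–lithium exchange on 9 (n-BuLi, THF, −78 °C) and transmetalation with ZnCl2 give the flavan-8-ylzinc chloride F8. Negishi coupling of F7 with F8 (Pd-PEPPSI-IPent, THF, rt) returns to the route at 15.

Step 6. Partial ionisation of the activated carbinol to the p-benzyloxybenzyl cation would erode the enantiomeric purity of the flavan. The fallback sets out from 6. Cyclodehydration (PPTS, toluene, 4 Å sieves, reflux) gives the 2-aryl-4H-chromene F9, and iridium-catalysed asymmetric hydrogenation of its enol-ether double bond (Ir–phosphinooxazoline catalyst, H2 50 bar, CH2Cl2) sets flavan C2 and returns to the route at 8.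

Step 15. Hydrogenolytic opening of the benzylic C–O ring bonds (C2′–O7, flavan C2–O1) may compete with removal of the last, hindered peri benzyl ether. The fallback sets out from 20 and ends at 21: Lewis-acid debenzylation with BCl3 and pentamethylbenzene as cation scavenger (CH2Cl2, −78 °C), which needs no hydrogen and makes no new compound (F0).

## Further compounds

F1 | step 14 | cis-6a,11a-dihydroxy-6a,11a-dihydro derivative of 18 (both hydroxyls anti to the C6 aryl group) | O1c2cc(OCc6ccccc6)c3c(c2[C@]2(O)Oc5cc(OCc7ccccc7)cc(OCc7ccccc7)c5[C@]2(O)[C@@H]1c1ccc(OCc2ccccc2)cc1)O[C@H](c1ccc(OCc2ccccc2)cc1)CC3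
F2 | step 13 | [4,6-bis(benzyloxy)benzofuran-3-yl][4-(benzyloxy)phenyl]methanone | O=C(c1ccc(OCc2ccccc2)cc1)c1coc2cc(OCc3ccccc3)cc(OCc3ccccc3)c12
F3 | step 13 | [4,6-bis(benzyloxy)-2-[(2S)-5-(benzyloxy)-2-[4-(benzyloxy)phenyl]-7-(methoxymethoxy)chroman-8-yl]benzofuran-3-yl][4-(benzyloxy)phenyl]methanone | COCOc1cc(OCc2ccccc2)c3c(c1-c1oc4cc(OCc5ccccc5)cc(OCc5ccccc5)c4c1C(=O)c1ccc(OCc4ccccc4)cc1)O[C@H](c1ccc(OCc4ccccc4)cc1)CC3
F4 | step 13 | [4,6-bis(benzyloxy)-2-[(2S)-5-(benzyloxy)-2-[4-(benzyloxy)phenyl]-7-hydroxychroman-8-yl]benzofuran-3-yl][4-(benzyloxy)phenyl]methanone | Oc1cc(OCc2ccccc2)c3c(c1-c1oc4cc(OCc5ccccc5)cc(OCc5ccccc5)c4c1C(=O)c1ccc(OCc4ccccc4)cc1)O[C@H](c1ccc(OCc4ccccc4)cc1)CC3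
F5 | step 13 | 7-O-triflate of F4 | O=S(=O)(Oc1cc(OCc2ccccc2)c3c(c1-c1oc4cc(OCc5ccccc5)cc(OCc5ccccc5)c4c1C(=O)c1ccc(OCc4ccccc4)cc1)O[C@H](c1ccc(OCc4ccccc4)cc1)CC3)C(F)(F)F
F6 | step 13 | (S)-carbinol from reduction of the ketone of F5 | O=S(=O)(Oc1cc(OCc2ccccc2)c3c(c1-c1oc4cc(OCc5ccccc5)cc(OCc5ccccc5)c4c1[C@@H](O)c1ccc(OCc4ccccc4)cc1)O[C@H](c1ccc(OCc4ccccc4)cc1)CC3)C(F)(F)F
F7 | step 11 | 4,6-bis(benzyloxy)-2-iodobenzofuran-3-carbaldehyde | O=Cc1c(I)oc2cc(OCc3ccccc3)cc(OCc3ccccc3)c12
F8 | step 11 | [(2S)-5-(benzyloxy)-2-[4-(benzyloxy)phenyl]-7-(methoxymethoxy)chroman-8-yl]zinc chloride | COCOc1cc(OCc2ccccc2)c2c(c1[Zn]Cl)O[C@H](c1ccc(OCc3ccccc3)cc1)CC2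
F9 | step 6 | 5-(benzyloxy)-2-[4-(benzyloxy)phenyl]-7-(methoxymethoxy)-4H-chromene | COCOc1cc(OCc2ccccc2)c2c(c1)OC(c1ccc(OCc3ccccc3)cc1)=CC2
F0 | step 15 | none | none
A1 | alternative 1 | 4,6-bis(benzyloxy)-3′-[4-(benzyloxy)phenyl]spiro[benzofuran-2,2′-oxiran]-3-one (aurone-type epoxide, aryl cis to the ring oxygen, one enantiomer shown) | O=C1c2c(OCc3ccccc3)cc(OCc3ccccc3)cc2O[C@]12O[C@H]2c1ccc(OCc2ccccc2)cc1
A2 | alternative 1 | (2S)-5-(benzyloxy)-2-[4-(benzyloxy)phenyl]chroman-7-ol | Oc1cc(OCc2ccccc2)c2c(c1)O[C@H](c1ccc(OCc3ccccc3)cc1)CC2
A3 | alternative 2 | trans-2-[4-(benzyloxy)phenyl]-3-[2-hydroxy-4,6-bis(benzyloxy)benzoyl]-2,3-dihydrobenzofuran fused at flavan O7/C8 of the (2S)-5-(benzyloxy)-2-[4-(benzyloxy)phenyl]chromane | O=C(c1c(O)cc(OCc2ccccc2)cc1OCc1ccccc1)[C@@H]1c2c(cc(OCc3ccccc3)c3c2O[C@H](c2ccc(OCc4ccccc4)cc2)CC3)O[C@H]1c1ccc(OCc2ccccc2)cc1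
A4 | alternative 3 | (2S)-2-[4-(benzyloxy)phenyl]benzofuran-3(2H)-one fused at flavan O7/C8 of the (2S)-5-(benzyloxy)-2-[4-(benzyloxy)phenyl]chromane | O=C1c2c(cc(OCc3ccccc3)c3c2O[C@H](c2ccc(OCc4ccccc4)cc2)CC3)O[C@H]1c1ccc(OCc2ccccc2)cc1
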